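Ring B is a 2-aryloxyhydroquinone: C1' carries the ether oxygen and C2' and C5' the hydroxyls. That 1,2,4-trioxygenated pattern maps onto an aryl semisquarate (C5', C6', C1', C2' with all three oxygens), leaving C3'–C4' as a vinyl group. Heating racemic 4-hydroxy-3-(2,3,5-tribromo-4-methoxyphenoxy)-4-vinylcyclobut-2-en-1-one should open the four-membered ring to a dienylketene, close the C4'–C5' bond and aromatise, creating ring B with the hindered diaryl ether already in place. The ether is therefore made beforehand as a vinylogous esterification of the ring A phenol, and tribromination of ring B plus O-demethylation finish the synthesis.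

Key step: step 7

Assumption: the target has no stereocentre and is achiral, so no enantiocontrol is needed. The only stereocentre on the route (the carbinol carbon of 12, racemic) is erased in step 7. Ring B is numbered C1' (O-aryl), C2' (OH), C3', C4', C5' (OH), C6'; ring A is numbered from its ether carbon C1.

Step 1
Reactants: 1 3,5-dibromo-4-methoxybenzaldehyde
Product: 3 3,5-dibromo-4-methoxyphenol, via aryl formate 2 (not isolated)
Conditions: mCPBA, CH2Cl2, 40 °C; then MeOH, Et3N (cat.), rt
Reagents that add atoms: mCPBA, OOC(=O)c1cccc(Cl)c1
Why: Baeyer–Villiger (Dakin-type) oxidation, in which the peracid adduct of the aldehyde should rearrange by migration of the p-alkoxyaryl group to formate 2, which is methanolysed in the same flask; aryl bromides and the methyl ether are inert to peracid.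

Step 2
Reactants: 3 3,5-dibromo-4-methoxyphenol
Product: 4 2,3,5-tribromo-4-methoxyphenol
Conditions: Br2 (1.0 equiv), CH2Cl2, 0 °C
Reagents that add atoms: bromine, BrBr
Why: Electrophilic aromatic bromination directed by the free hydroxyl to its ortho positions (C2 and C6 are equivalent, C4 is blocked), and one equivalent at 0 °C should stop at the monobromide because each bromine deactivates the ring further.

Step 3
Reactants: 5 diisopropyl squarate
Product: 7 3-isopropoxycyclobut-3-ene-1,2-dione, via hydroxycyclobutenone 6 (not isolated)
Conditions: LiAlH(OtBu)3, THF, −20 → 0 °C; aq. HCl quench; then conc. HCl (cat.), CH2Cl2, rt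
Reagents that add atoms: none
Why: Chemoselective hydride reduction of one squarate carbonyl by the bulky alkoxyaluminium hydride gives racemic carbinol 6, which under acid catalysis should ionise, transpose its oxygen and lose isopropanol (hydrolysis of a vinylogous ester) to unveil the semisquarate, the carbinol centre being lost at once.

Step 4
Reactants: 7 3-isopropoxycyclobut-3-ene-1,2-dione
Product: 8 semisquaric acid (3-hydroxycyclobut-3-ene-1,2-dione)
Conditions: 2 M aq. HCl, THF, rt → 40 °C; evaporate, dry azeotropically (PhMe)
Reagents that add atoms: water, O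
Why: Acid-catalysed hydrolysis of a vinylogous ester (addition of water at C3, loss of isopropanol), which should leave the strongly acidic semisquaric acid as the residue after evaporation.

Step 5
Reactants: 8 semisquaric acid; 4 2,3,5-tribromo-4-methoxyphenol
Product: 10 3-(2,3,5-tribromo-4-methoxyphenoxy)cyclobut-3-ene-1,2-dione, via semisquaric chloride 9 (not isolated)
Conditions: (COCl)2, DMF (cat.), CH2Cl2, 0 °C → rt; evaporate; then 4, 2,6-lutidine, CH2Cl2, −40 → 0 °C
Reagents that add atoms: none
Why: Vinylogous acid chloride formation (Vilsmeier-type activation by oxalyl chloride/DMF) followed by addition–elimination of the phenol at the chlorine-bearing carbon, i.e. a vinylogous Schotten–Baumann esterification, in which the hindered pyridine only scavenges HCl and the hydroxyl is the single nucleophilic site of 4.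

Step 6
Reactants: 10 3-(2,3,5-tribromo-4-methoxyphenoxy)cyclobut-3-ene-1,2-dione; 11 vinylmagnesium bromide
Product: 12 rac-4-hydroxy-3-(2,3,5-tribromo-4-methoxyphenoxy)-4-vinylcyclobut-2-en-1-one
Conditions: CH2=CHMgBr (1.05 equiv), THF, −78 °C; sat. aq. NH4Cl at −78 °C
Reagents that add atoms: vinylmagnesium bromide (11), C=C[Mg]Br
Why: Grignard 1,2-addition to the ketone-like carbonyl next to the aryloxy-bearing carbon, which is more electrophilic than the vinylogous ester carbonyl; at −78 °C the vinyl Grignard should not exchange with aryl bromides, the new carbinol centre is formed racemic (it is erased in step 7), and a regioisomeric adduct would converge on the same hydroquinone.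

Step 7
Reactants: 12 rac-4-hydroxy-3-(2,3,5-tribromo-4-methoxyphenoxy)-4-vinylcyclobut-2-en-1-one
Product: 15 2-(2,3,5-tribromo-4-methoxyphenoxy)benzene-1,4-diol, via dienylketene 13 (not isolated), via cyclohexadienone 14 (not isolated)
Conditions: PhMe (degassed, ca. 0.02 M), 100 °C, Ar
Reagents that add atoms: none
Why: Thermal conrotatory 4π-electrocyclic opening of the cyclobutenone cleaves the bond between the carbinol carbon and the carbonyl carbon to give the (Z)-dienylketene 13, whose ketene carbon and vinyl terminus then join (the C4'–C5' bond) to dienone 14, which enolises to the aromatic hydroquinone. The closest known reaction type is the Moore–Liebeskind ring expansion of 4-alkenyl-4-hydroxycyclobutenones to hydroquinones. Ring B is closed as a six-membered carbocycle by a thermally allowed disrotatory 6π-electrocyclisation of the ketene C=C, the enol ether C=C and the vinyl C=C, not by an ionic cyclisation. No stereocentre is created, and the racemic carbinol carbon of 12 becomes the sp2 carbon C2'. The step needs torquoselectivity in the ring opening: the strongly donating hydroxyl rotates outward, which forces the vinyl group inward, next to the ketene, so that electrocyclisation should outrun lactonisation to a butenolide. The aryl vinylogous ester should survive because the medium is neutral, aprotic, dilute and oxygen-free at about 100 °C, and once ring B is aromatic the C1'–O bond is an ordinary robust diaryl ether.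

Step 8
Reactants: 15 2-(2,3,5-tribromo-4-methoxyphenoxy)benzene-1,4-diol
Product: 16 2,3,5-tribromo-6-(2,3,5-tribromo-4-methoxyphenoxy)benzene-1,4-diol
Conditions: Br2 (3.2 equiv), AcOH, rt; aq. Na2S2O4 work-up
Reagents that add atoms: bromine, BrBr
Why: Electrophilic aromatic bromination of the hydroquinone ring, by far the most electron-rich site, at its three free positions C3', C4' and C6', while ring A is deactivated by three bromines and its single C–H is flanked by bromine and the ether oxygen; the dithionite wash destroys excess bromine and returns any material oxidised to the quinone level to the hydroquinone.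

Step 9
Reactants: 16 2,3,5-tribromo-6-(2,3,5-tribromo-4-methoxyphenoxy)benzene-1,4-diol
Product: 17 2,3,5-tribromo-6-(2,3,5-tribromo-4-hydroxyphenoxy)benzene-1,4-diol
Conditions: BBr3 (5 equiv), CH2Cl2, −78 °C → rt; H2O
Reagents that add atoms: none
Why: Lewis-acid-mediated O-demethylation (BBr3 cleavage of an aryl methyl ether), in which boron coordinates the di-ortho-bromo-flanked methoxy oxygen and bromide removes the methyl group by SN2, while the diaryl ether, the aryl bromides and the phenols (transient borates, hydrolysed on work-up) should be untouched.

Compound list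
1 | 3,5-dibromo-4-methoxybenzaldehyde | COc1c(Br)cc(C=O)cc1Br | starting material
2 | 3,5-dibromo-4-methoxyphenyl formate | COc1c(Br)cc(OC=O)cc1Br | intermediate
3 | 3,5-dibromo-4-methoxyphenol | COc1c(Br)cc(O)cc1Br | intermediate
4 | 2,3,5-tribromo-4-methoxyphenol | COc1c(Br)cc(O)c(Br)c1Br | intermediate
5 | diisopropyl squarate (3,4-diisopropoxycyclobut-3-ene-1,2-dione) | CC(C)OC1=C(OC(C)C)C(=O)C1=O | starting material
6 | rac-4-hydroxy-2,3-diisopropoxycyclobut-2-en-1-one | CC(C)OC1=C(OC(C)C)C(O)C1=O | intermediate
7 | 3-isopropoxycyclobut-3-ene-1,2-dione (isopropyl semisquarate) | CC(C)OC1=CC(=O)C1=O | intermediate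
8 | semisquaric acid (3-hydroxycyclobut-3-ene-1,2-dione) | OC1=CC(=O)C1=O | intermediate
9 | semisquaric chloride (3-chlorocyclobut-3-ene-1,2-dione) | ClC1=CC(=O)C1=O | intermediate
10 | 3-(2,3,5-tribromo-4-methoxyphenoxy)cyclobut-3-ene-1,2-dione | COc1c(Br)cc(OC2=CC(=O)C2=O)c(Br)c1Br | intermediate
11 | vinylmagnesium bromide | C=C[Mg]Br | starting material
12 | rac-4-hydroxy-3-(2,3,5-tribromo-4-methoxyphenoxy)-4-vinylcyclobut-2-en-1-one | C=CC1(O)C(Oc2cc(Br)c(OC)c(Br)c2Br)=CC1=O | intermediate
13 | (3Z)-4-hydroxy-3-(2,3,5-tribromo-4-methoxyphenoxy)hexa-1,3,5-trien-1-one (dienylketene, vinyl cis to the ketene) | O=C=C/C(Oc1cc(Br)c(OC)c(Br)c1Br)=C(/O)C=C | intermediate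
14 | 4-hydroxy-3-(2,3,5-tribromo-4-methoxyphenoxy)cyclohexa-2,4-dien-1-one | O=C1CC=C(O)C(Oc2cc(Br)c(OC)c(Br)c2Br)=C1 | intermediate
15 | 2-(2,3,5-tribromo-4-methoxyphenoxy)benzene-1,4-diol | COc1c(Br)cc(Oc2cc(O)ccc2O)c(Br)c1Br | intermediate
16 | 2,3,5-tribromo-6-(2,3,5-tribromo-4-methoxyphenoxy)benzene-1,4-diol | COc1c(Br)cc(Oc2c(O)c(Br)c(Br)c(O)c2Br)c(Br)c1Br | intermediate
17 | 2,3,5-tribromo-6-(2,3,5-tribromo-4-hydroxyphenoxy)benzene-1,4-diol (achiral) | Oc1c(Br)cc(Oc2c(O)c(Br)c(Br)c(O)c2Br)c(Br)c1Br | target

Total step count: 9. Longest linear sequence: 7 steps (5 → 17 through steps 3–9; equally 1 → 17 through steps 1, 2 and 5–9).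

Steps most likely to fail

Step 7. The ring opening may proceed with the hydroxyl turning inward, so that the ketene is trapped as a butenolide. The aryloxy group may also be lost from the vinylogous ester before the four-membered ring opens. Fallback: the diaryl ether is made by a copper-mediated O-arylation instead. It sets out from phenol 4, which is coupled with commercial 2,5-dimethoxyphenylboronic acid under Chan–Lam–Evans conditions (Cu(OAc)2, pyridine, 4 Å sieves, CH2Cl2, air, rt; aryl bromides are inert) to give 2-(2,3,5-tribromo-4-methoxyphenoxy)-1,4-dimethoxybenzene F1. Oxidative demethylation of the electron-rich ring with ceric ammonium nitrate (MeCN/H2O, 0 °C) should give 2-(2,3,5-tribromo-4-methoxyphenoxy)cyclohexa-2,5-diene-1,4-dione F2, and reduction with aqueous Na2S2O4 returns to the route at hydroquinone 15.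

Step 6. The vinyl nucleophile may attack the aryloxy-bearing carbon by conjugate addition–elimination and expel the aryloxide, or may undergo halogen–metal exchange with the polybrominated ring. Fallback: the two carbons are introduced as a less basic alkynyl nucleophile and reduced afterwards. It sets out from 10, to which ethynylmagnesium bromide is added (THF, −40 °C, cold NH4Cl quench) to give rac-4-ethynyl-4-hydroxy-3-(2,3,5-tribromo-4-methoxyphenoxy)cyclobut-2-en-1-one F3. Lindlar semi-hydrogenation (H2, Pd/CaCO3–Pb, quinoline, EtOAc, rt), which should spare aryl bromides and the ring enone, then returns to the route at 12.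

Step 5. The semisquaric chloride may decompose or oligomerise before the weakly nucleophilic, hindered phenol has acylated, and the aryl vinylogous ester may hydrolyse during isolation. Fallback: the C–H of the semisquarate is installed after the ester bond. It sets out from phenol 4 and squaric dichloride (3,4-dichlorocyclobut-3-ene-1,2-dione, commercial or one step from squaric acid). One equivalent of 4 with 2,6-lutidine in CH2Cl2 at −40 °C should give the monosubstitution product 3-chloro-4-(2,3,5-tribromo-4-methoxyphenoxy)cyclobut-3-ene-1,2-dione F4. Palladium-catalysed hydrodechlorination of this vinylogous acid chloride with Bu3SnH (Pd(PPh3)4 cat., PhMe, rt, as in the tin hydride reduction of acid chlorides to aldehydes) returns to the route at 10.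

Further compounds
F1 | step 7 | 2-(2,3,5-tribromo-4-methoxyphenoxy)-1,4-dimethoxybenzene | COc1ccc(OC)c(Oc2cc(Br)c(OC)c(Br)c2Br)c1
F2 | step 7 | 2-(2,3,5-tribromo-4-methoxyphenoxy)cyclohexa-2,5-diene-1,4-dione | COc1c(Br)cc(OC2=CC(=O)C=CC2=O)c(Br)c1Br
F3 | step 6 | rac-4-ethynyl-4-hydroxy-3-(2,3,5-tribromo-4-methoxyphenoxy)cyclobut-2-en-1-one | C#CC1(O)C(Oc2cc(Br)c(OC)c(Br)c2Br)=CC1=O
F4 | step 5 | 3-chloro-4-(2,3,5-tribromo-4-methoxyphenoxy)cyclobut-3-ene-1,2-dione | COc1c(Br)cc(OC2=C(Cl)C(=O)C2=O)c(Br)c1Br
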